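Assumption (chemistry): compounds 15 and 16 are racemic and 17 is a pair of C4 epimers. This centre becomes an aromatic CH in step 14, so no control over it is attempted. TBS stands for tert-butyldimethylsilyl throughout.

## Analysis of the target

Compound 30 is an 18-membered macrocycle made of four benzene rings. Ring A carries the carbinol at C1, hydroxyls at C3 and C4 and an aryl ether at C5. Ring B is a para-phenylene, ring C is 1,2,3-trisubstituted (ethano bridge, aryl ether, hydroxyl) and ring D is a meta-phenylene. The rings are tied together by two diaryl ether oxygens (A–O–B and C–O–D), a CH2CH2 bridge between rings B and C, and a CH(OH)–CH2 bridge between rings A and D. The only stereocentre is the (S)-configured benzylic carbinol; with no second centre to relay from, it must be set by a chiral reagent or catalyst. The free catechol of ring A is sensitive to oxidation in base. The carbinol is para to the C4 hydroxyl, so acid or hot base can ionise it through a para-quinone methide and cause racemisation or dehydration. The synthesis is hard for three reasons: the contiguous oxygens O3, O4 and O5 of ring A must be told apart with only O5 arylated, a large ring must be closed, and a lone stereocentre must be carried through that closure. The strategy rests on the ring A pattern itself: three neighbouring oxygens, C1 para to the middle one, C2 and C6 unsubstituted. This is the pattern of a 2,3-dialkoxyphenol grown from a squaric acid derived cyclobutenone, whose carbonyl carbon ends as the one free phenol at C5.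

## Retrosynthetic reasoning

30 ⇒ 29 ⇒ 28. The last operations only remove protecting groups and saturate one double bond. The carbinol oxygen stays silylated until the end (29), because once O4 is free the unprotected benzylic alcohol is the most fragile site in the molecule. The final desilylation is therefore run buffered and cold. The three phenolic oxygens are benzyl ethers, so one hydrogenation of stilbene 28 both reduces the C=C bond and frees them.

28 ⇒ 26 (⇒ 25 ⇒ 23). The macrocycle is opened at the ethano bridge between rings B and C, written as a C=C bond. This bond is far from the stereocentre, and both carbons are available at the right oxidation level (the formyl carbon of 21 and the formyl carbon of 1). Olefination of a benzylic ylide with an aromatic aldehyde is also the best-tested closure for 18-membered rings of this family. The forward step must favour ring closure over chain growth, which is a matter of dilution. Phosphonium salt 26 comes from bromide 25 and alcohol 23.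

23 ⇒ 22 ⇒ 20 + 21. The ring A–O–ring B ether is cut at the O–ring B bond. In 20 the oxygen at C5 is the only free hydroxyl, and 21 is activated for SNAr by its formyl group, which then serves unchanged as the Wittig acceptor. The ylide carbon on ring C is carried as a primary silyl ether and released selectively (22 to 23). An ester was not used at that position: it would have to survive an acetylide addition earlier and a hydride reduction next to an aldehyde later.

20 ⇒ 17. This is the central disconnection. Ring A is not taken from a gallic acid type arene, whose three oxygens would need stepwise protection. It is cut at C5–C6 (retro-electrocyclisation) and folded back into the four-membered ring of 17. C2 to C5 then come from 13, and C1 and C6 from alkyne 7. The gain is that the difference between O5 (free) and O3/O4 (benzylated) is written into the connectivity, because the carbonyl carbon of 17 becomes C5. The forward reaction must open the cyclobutenone and close the benzene ring without disturbing the silylated carbinol attached to the reacting alkene.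

17 ⇒ 12 + 16. The bond between C4 of the cyclobutenone and the internal alkene carbon is cut, giving chloride 16 and α-stannyl alkene 12 for a Stille coupling. This keeps the chiral fragment and the squarate fragment apart until late. Chloride 16 is three steps from 13 through 14 and 15, and the benzyl groups on O3 and O4 are simply the ester groups of 14.

12 ⇒ 11 ⇒ 10 ⇒ 9 ⇒ 8. The stannane is traced to terminal alkyne 11 by Markovnikov hydrostannation, and the stereocentre to ynone 8 by asymmetric transfer hydrogenation, the only stereo-defining step. An ynone is the right prochiral precursor because its two flanks differ strongly and because the alkyne is the two-carbon unit that ring A needs. Both hydroxyls of 9 are silylated in one operation (10), so the ring C hydroxymethyl group is protected at no extra cost.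

8 ⇒ 6 + 7, and 6 ⇒ 5 ⇒ 2 + 4. The ynone is cut at the acyl–alkyne bond, giving Weinreb amide 6 and alkyne 7. The ring C–O–ring D ether is cut at the O–ring C bond, because SNAr there is driven by the ortho formyl group of 2. After the coupling (5) that formyl group is reduced (6), so it can neither add the acetylide nor be reduced without control in the hydrogenation step. Compound 2 is the benzyl ether of 1, and 4 is the amide of 3.

## Alternatives that were turned down

Alternative 1: The carbinol C–CH2 bond is cut by a retro-[1,2]-Wittig shift, leading back to a 19-membered macrocyclic benzyl ether A2 that carries tin on the ring A benzylic carbon. In the forward sense, tin–lithium exchange with an alkyllithium gives an α-alkoxy carbanion, the ring D benzyl group moves from oxygen to carbon, and the ring contracts to carbinol A1.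
- For: the large ring is closed by a simple benzylic etherification, easier than any C–C macrocyclisation. The carbinol oxygen is present from the start and needs no protecting group. On both points this route is stronger than the chosen one.
- Against: the shift passes through a radical pair, and the carbanion is benzylic as well as α-oxygenated, so it is configurationally labile. Transfer of configuration from A2 to A1 is therefore uncertain. Shifts into the ortho position of ring D and [1,4] pathways compete.
- Against: A2 itself needs an enantioenriched α-stannyl ether, and ring A still has to be built with three differentiated oxygens by protecting-group chemistry.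
- Comparison: the chosen route sets the centre by catalyst control on an open-chain ketone and never makes it a reactive centre again, and it obtains the ring A oxygen pattern from connectivity.

Alternative 2: Two C–C bonds of ring B are cut, tracing that ring to pyrone A4 and aryl ethynyl ether A5. Forward, an inverse-demand [4+2] cycloaddition followed by decarboxylation gives the open-chain ketone A3 with the aryloxy group para to the acyl group.
- For: the ring A–O–ring B ether is formed without any aryl–oxygen coupling, and two large halves are joined in one step. On the ether bond this route is stronger than the SNAr of the chosen one.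
- Against: ring B is a bare para-phenylene that 21 supplies ready-made, so the ring synthesis is spent where it is least needed. A5 is prone to hydrolysis and thermal decomposition, and A4 carries an enolisable benzylic ketone.
- Against: after A3 the macrocycle is still open, one ketone must be deoxygenated while a second is reduced asymmetrically, and ring A again comes from a selectively protected arene.
- Comparison: the chosen route places its ring construction on ring A, where it removes the protecting-group problem, and it is shorter after the key step.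

Alternative 3: The ring D aryl–CH2 bond is cut, leading to the open-chain methyl ketone and aryl bromide A7. Forward, a palladium-catalysed enolate arylation with a bulky phosphine and an alkoxide base closes the 18-membered ring as deoxybenzoin A6, which is then reduced asymmetrically.
- For: this is probably the shortest of the four plans by several steps. The ethers and the ethano bridge are made by routine reactions, and the stereocentre is set last on an aryl benzyl ketone, a good substrate class. On step count and on late stereocontrol it is stronger than the chosen route.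
- Against: enolate arylation is bimolecular by nature and little tested for rings of this size. The product ketone is more acidic than the starting methyl ketone and can be arylated again. Hot alkoxide is needed.
- Against: ring A must again be assembled as a 3,4-dibenzylated, 5-arylated gallate derivative by selective protection, and the face selectivity of a reduction inside a cyclophane is less predictable than on an open chain.
- Comparison: the chosen route offers a ring closure with strong precedent for this ring type, an early and well-understood stereo-defining step, and a ring A whose oxygens are differentiated without selective protection.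

Key step: step 14

## Route

Step 1
Reactants: 1 2-fluoro-3-hydroxybenzaldehyde
Product: 2 3-(benzyloxy)-2-fluorobenzaldehyde
Conditions: BnBr, K2CO3, DMF, 23 °C
Reagents that add atoms: benzyl bromide, BrCc1ccccc1
Why: Williamson etherification of the phenoxide; the benzyl group masks the future ring C hydroxyl until the final hydrogenolysis and leaves the fluorine activated by the ortho formyl group.

Step 2
Reactants: 3 3-hydroxyphenylacetic acid
Product: 4 2-(3-hydroxyphenyl)-N-methoxy-N-methylacetamide
Conditions: MeNHOMe·HCl, EDC·HCl, HOBt (cat.), iPr2NEt, CH2Cl2, 0 → 23 °C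
Reagents that add atoms: N,O-dimethylhydroxylamine hydrochloride, CNOC.Cl
Why: Carbodiimide amide coupling to the Weinreb amide; any aryl ester formed at the free phenol is itself an acylating agent and is aminolysed.

Step 3
Reactants: 2 3-(benzyloxy)-2-fluorobenzaldehyde; 4 2-(3-hydroxyphenyl)-N-methoxy-N-methylacetamide
Product: 5 2-{3-[2-(benzyloxy)-6-formylphenoxy]phenyl}-N-methoxy-N-methylacetamide
Conditions: K2CO3, DMF, 110 °C
Reagents that add atoms: none
Why: SNAr; the phenoxide of 4 displaces fluoride ortho to the formyl group, which stabilises the Meisenheimer intermediate, and the ring C–O–ring D ether is formed.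

Step 4
Reactants: 5 2-{3-[2-(benzyloxy)-6-formylphenoxy]phenyl}-N-methoxy-N-methylacetamide
Product: 6 2-{3-[2-(benzyloxy)-6-(hydroxymethyl)phenoxy]phenyl}-N-methoxy-N-methylacetamide
Conditions: NaBH4, MeOH–THF, 0 °C
Reagents that add atoms: none
Why: Chemoselective borohydride reduction of the aldehyde, the Weinreb amide being inert; the carbon is brought to the oxidation level needed for the later ylide and is removed from the reach of the acetylide.

Step 5
Reactants: 6 2-{3-[2-(benzyloxy)-6-(hydroxymethyl)phenoxy]phenyl}-N-methoxy-N-methylacetamide; 7 ethynyltrimethylsilane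
Product: 8 1-{3-[2-(benzyloxy)-6-(hydroxymethyl)phenoxy]phenyl}-4-(trimethylsilyl)but-3-yn-2-one
Conditions: 7 (3 equiv), n-BuLi (3 equiv), THF, −78 °C; then 6, −78 → 0 °C; aq. NH4Cl
Reagents that add atoms: none
Why: Weinreb ketone synthesis; acylation of the lithium acetylide stops at the ketone, one equivalent of acetylide being spent on the free hydroxyl, and the silyl cap keeps the ynone from conjugate addition.

Step 6
Reactants: 8 1-{3-[2-(benzyloxy)-6-(hydroxymethyl)phenoxy]phenyl}-4-(trimethylsilyl)but-3-yn-2-one
Product: 9 (S)-1-{3-[2-(benzyloxy)-6-(hydroxymethyl)phenoxy]phenyl}-4-(trimethylsilyl)but-3-yn-2-ol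
Conditions: Ru[(S,S)-TsDPEN](p-cymene) (2 mol%), 2-propanol, 25 °C
Reagents that add atoms: none
Why: Noyori asymmetric transfer hydrogenation of an α,β-acetylenic ketone under base-free conditions; the (S,S)-ligand should place the alkynyl group where the aryl group of simple aryl ketones sits and deliver hydride to the face that gives the (S)-carbinol, the only stereocentre of the route.

Step 7
Reactants: 9 (S)-1-{3-[2-(benzyloxy)-6-(hydroxymethyl)phenoxy]phenyl}-4-(trimethylsilyl)but-3-yn-2-ol
Product: 10 bis(TBS) ether of 9, silylated at the secondary propargylic and the primary benzylic oxygen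
Conditions: TBSCl (2.4 equiv), imidazole, DMF, 23 °C
Reagents that add atoms: tert-butyldimethylsilyl chloride, CC(C)(C)[Si](C)(C)Cl
Why: Imidazole-promoted silylation of both hydroxyls in one operation; the stereocentre is not involved.

Step 8
Reactants: 10 bis(TBS) ether of 9
Product: 11 (S)-terminal alkyne, tert-butyl{[(2S)-1-{3-[2-(benzyloxy)-6-(TBS-oxymethyl)phenoxy]phenyl}but-3-yn-2-yl]oxy}dimethylsilane
Conditions: K2CO3 (0.3 equiv), MeOH, 23 °C
Reagents that add atoms: none
Why: Methanolysis of the alkynyl C–Si bond; alkyl TBS ethers are stable to carbonate in methanol.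

Step 9
Reactants: 11 (S)-terminal alkyne
Product: 12 (S)-α-stannyl alkene, the 2-(tributylstannyl)but-1-ene obtained by adding Sn to the internal and H to the terminal alkyne carbon of 11
Conditions: Bu3SnH, Mo(CO)3(CNtBu)3 (3 mol%), hydroquinone (10 mol%), THF, 55 °C
Reagents that add atoms: tributyltin hydride, CCCC[SnH](CCCC)CCCC
Why: Molybdenum-catalysed syn hydrostannation of a terminal propargylic ether, which places tin on the internal carbon; hydroquinone suppresses the radical pathway that would give the terminal stannane.

Step 10
Reactants: 13 squaric acid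
Product: 14 dibenzyl squarate, 3,4-bis(benzyloxy)cyclobut-3-ene-1,2-dione
Conditions: BnOH (4 equiv), toluene, reflux, Dean–Stark trap
Reagents that add atoms: benzyl alcohol, OCc1ccccc1
Why: Azeotropic esterification of the vinylogous diacid, which is acidic enough to catalyse its own esterification; the two benzyl groups become the protecting groups of O3 and O4.

Step 11
Reactants: 14 dibenzyl squarate
Product: 15 2,3-bis(benzyloxy)-4-hydroxycyclobut-2-en-1-one (racemic)
Conditions: LiAlH(OtBu)3 (1.05 equiv), THF, −78 °C
Reagents that add atoms: none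
Why: 1,2-Reduction of one of two equivalent carbonyl groups by a bulky hydride; the remaining carbonyl is a vinylogous ester and is not reduced further.

Step 12
Reactants: 15 2,3-bis(benzyloxy)-4-hydroxycyclobut-2-en-1-one
Product: 16 2,3-bis(benzyloxy)-4-chlorocyclobut-2-en-1-one (racemic)
Conditions: PPh3, CCl4, MeCN, 0 → 23 °C
Reagents that add atoms: carbon tetrachloride, ClC(Cl)(Cl)Cl
Why: Appel reaction; SN2 displacement of the alkoxyphosphonium group α to the carbonyl under neutral conditions, which avoids the acid-induced loss of a benzyloxy group to a cyclobutenedione.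

Step 13
Reactants: 12 (S)-α-stannyl alkene; 16 2,3-bis(benzyloxy)-4-chlorocyclobut-2-en-1-one
Product: 17 2,3-bis(benzyloxy)-4-[(3S)-3-(TBS-oxy)-4-{3-[2-(benzyloxy)-6-(TBS-oxymethyl)phenoxy]phenyl}but-1-en-2-yl]cyclobut-2-en-1-one (both C4 epimers)
Conditions: Pd2(dba)3 (2.5 mol%), tri(2-furyl)phosphine (10 mol%), CuI (10 mol%), DMF–THF, 25–40 °C
Reagents that add atoms: none
Why: Stille coupling; oxidative addition of the allylic, α-keto C–Cl bond to zerovalent palladium, copper-assisted transfer of the alkenyl group from tin and reductive elimination at the CH terminus, a coupling established for squarate-derived 4-chlorocyclobutenones. The temperature is held low so that 17 can be handled before it rearranges.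

Step 14
Reactants: 17 4-alkenyl-2,3-bis(benzyloxy)cyclobutenone
Product: 20 2,3-bis(benzyloxy)-5-[(1S)-1-(TBS-oxy)-2-{3-[2-(benzyloxy)-6-(TBS-oxymethyl)phenoxy]phenyl}ethyl]phenol, via dienylketene 18 (not isolated), via cyclohexa-2,4-dienone 19 (not isolated)
Conditions: toluene (0.02 M), 100 °C, argon
Reagents that add atoms: none
Why: Heating should trigger a thermally allowed conrotatory 4π ring opening that breaks the C1–C4 bond of the strained ring and gives dienylketene 18. Only the isomer with the alkenyl group turned towards the ketene can react further; the out-rotated isomer cannot cyclise, but the opening is reversible, so it returns to 17 and is drawn through the productive channel. Disrotatory 6π-electrocyclisation of 18 joins the ketene carbon (the old carbonyl carbon) to the CH2 terminus of the 1,1-disubstituted alkene and closes the six-membered carbocycle of ring A as dienone 19, which tautomerises irreversibly to phenol 20. The closest known reaction type is the thermal rearrangement of 4-alkenyl- and 4-arylcyclobutenones to phenols, which is also the closing sequence of the Danheiser benzannulation. No stereocentre is created, and both C4 epimers converge because C4 becomes the aromatic C2–H. The selectivity needed is regiochemical and is fixed by connectivity: the carbonyl carbon ends as C5–OH and the two benzyloxy carbons as C4 and C3, so the only free phenol is the one to be arylated. The (S)-silyl ether carbon is a spectator on C1, lies outside the reacting π system and meets only neutral conditions, so its configuration should be retained.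

Step 15
Reactants: 20 ring A phenol; 21 4-fluorobenzaldehyde
Product: 22 4-{2,3-bis(benzyloxy)-5-[(1S)-1-(TBS-oxy)-2-{3-[2-(benzyloxy)-6-(TBS-oxymethyl)phenoxy]phenyl}ethyl]phenoxy}benzaldehyde
Conditions: K2CO3, DMF, 100 °C
Reagents that add atoms: none
Why: SNAr of the only free phenoxide on the para-formyl-activated aryl fluoride; the ring A–O–ring B ether is formed and the aldehyde for the ring closure arrives with it.

Step 16
Reactants: 22 ring B aldehyde with two TBS ethers
Product: 23 primary benzylic alcohol, 4-{2,3-bis(benzyloxy)-5-[(1S)-1-(TBS-oxy)-2-{3-[2-(benzyloxy)-6-(hydroxymethyl)phenoxy]phenyl}ethyl]phenoxy}benzaldehyde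
Conditions: HF·pyridine, pyridine, THF, 0 °C
Reagents that add atoms: none
Why: Sterically controlled selective desilylation; the unhindered primary benzylic silyl ether should be cleaved well before the secondary one flanked by an aryl and a benzyl group, and the buffered medium leaves the aldehyde untouched.

Step 17
Reactants: 23 primary benzylic alcohol
Product: 25 benzylic bromide, 4-{2,3-bis(benzyloxy)-5-[(1S)-1-(TBS-oxy)-2-{3-[2-(benzyloxy)-6-(bromomethyl)phenoxy]phenyl}ethyl]phenoxy}benzaldehyde, via mesylate 24 (not isolated)
Conditions: MsCl, Et3N, CH2Cl2, −10 °C; then LiBr, THF, 23 °C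
Reagents that add atoms: lithium bromide, [Li+].[Br-]; methanesulfonyl chloride, CS(=O)(=O)Cl (its atoms stay only in 24)
Why: Sulfonylation followed by SN2 displacement with bromide (Finkelstein type); these conditions do not touch the aldehyde, unlike phosphine/tetrahalomethane reagents.

Step 18
Reactants: 25 benzylic bromide
Product: 26 benzyltriphenylphosphonium bromide carrying the ring B aldehyde
Conditions: PPh3, toluene, 80 °C
Reagents that add atoms: triphenylphosphine, c1ccc(cc1)P(c1ccccc1)c1ccccc1
Why: SN2 quaternisation of the phosphine by the benzylic bromide; without base the aldehyde is inert.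

Step 19
Reactants: 26 phosphonium bromide
Product: 28 18-membered macrocyclic stilbene, the tri-O-benzyl O-TBS derivative of the target with a CH=CH bridge between rings B and C (E/Z mixture), via phosphonium ylide 27 (not isolated)
Conditions: NaOMe, CH2Cl2, 23 °C, slow addition of 26 to a final concentration of about 1 mM
Reagents that add atoms: none
Why: Intramolecular Wittig reaction of a semi-stabilised benzylic ylide with the aromatic aldehyde under high dilution, a closure well established for rings of this type; the alkene geometry is irrelevant because the bond is hydrogenated next.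

Step 20
Reactants: 28 macrocyclic stilbene
Product: 29 (S)-O-TBS ether of the target, with the three phenols free and the ethano bridge saturated
Conditions: H2 (1 atm), Pd/C (10%), EtOAc–EtOH, 23 °C
Reagents that add atoms: none
Why: Catalytic hydrogenation saturates the stilbene and hydrogenolyses the three benzyl ethers; in a neutral solvent the hindered secondary benzylic silyl ether should resist C–O hydrogenolysis.

Step 21
Reactants: 29 (S)-O-TBS ether of the target
Product: 30 target CNP0333307.1, the (S)-carbinol
Conditions: Bu4NF, AcOH (1:1), THF, 0 → 23 °C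
Reagents that add atoms: none
Why: Fluoride-induced desilylation; buffering with acetic acid keeps the phenols protonated, so neither catechol oxidation nor para-quinone methide formation at the carbinol should occur and the configuration is retained.

## Compound list

1 | 2-fluoro-3-hydroxybenzaldehyde | O=Cc1cccc(O)c1F | starting material
2 | 3-(benzyloxy)-2-fluorobenzaldehyde | O=Cc1cccc(OCc2ccccc2)c1F | intermediate
3 | 3-hydroxyphenylacetic acid | OC(=O)Cc1cccc(O)c1 | starting material
4 | 2-(3-hydroxyphenyl)-N-methoxy-N-methylacetamide | CON(C)C(=O)Cc1cccc(O)c1 | intermediate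
5 | 2-{3-[2-(benzyloxy)-6-formylphenoxy]phenyl}-N-methoxy-N-methylacetamide | CON(C)C(=O)Cc1cccc(Oc2c(C=O)cccc2OCc2ccccc2)c1 | intermediate
6 | 2-{3-[2-(benzyloxy)-6-(hydroxymethyl)phenoxy]phenyl}-N-methoxy-N-methylacetamide | CON(C)C(=O)Cc1cccc(Oc2c(CO)cccc2OCc2ccccc2)c1 | intermediate
7 | ethynyltrimethylsilane | C#C[Si](C)(C)C | starting material
8 | 1-{3-[2-(benzyloxy)-6-(hydroxymethyl)phenoxy]phenyl}-4-(trimethylsilyl)but-3-yn-2-one | C[Si](C)(C)C#CC(=O)Cc1cccc(Oc2c(CO)cccc2OCc2ccccc2)c1 | intermediate
9 | (S)-1-{3-[2-(benzyloxy)-6-(hydroxymethyl)phenoxy]phenyl}-4-(trimethylsilyl)but-3-yn-2-ol | C[Si](C)(C)C#C[C@@H](O)Cc1cccc(Oc2c(CO)cccc2OCc2ccccc2)c1 | intermediate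
10 | bis(TBS) ether of 9 | C[Si](C)(C)C#C[C@@H](O[Si](C)(C)C(C)(C)C)Cc1cccc(Oc2c(CO[Si](C)(C)C(C)(C)C)cccc2OCc2ccccc2)c1 | intermediate
11 | (S)-terminal alkyne, bis(TBS) ether | C#C[C@@H](O[Si](C)(C)C(C)(C)C)Cc1cccc(Oc2c(CO[Si](C)(C)C(C)(C)C)cccc2OCc2ccccc2)c1 | intermediate
12 | (S)-2-(tributylstannyl)but-1-ene derivative (α-stannyl alkene) | C=C([Sn](CCCC)(CCCC)CCCC)[C@@H](O[Si](C)(C)C(C)(C)C)Cc1cccc(Oc2c(CO[Si](C)(C)C(C)(C)C)cccc2OCc2ccccc2)c1 | intermediate
13 | squaric acid | OC1=C(O)C(=O)C1=O | starting material
14 | dibenzyl squarate | O=C1C(=O)C(OCc2ccccc2)=C1OCc1ccccc1 | intermediate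
15 | 2,3-bis(benzyloxy)-4-hydroxycyclobut-2-en-1-one (racemic) | O=C1C(OCc2ccccc2)=C(OCc2ccccc2)C1O | intermediate
16 | 2,3-bis(benzyloxy)-4-chlorocyclobut-2-en-1-one (racemic) | O=C1C(OCc2ccccc2)=C(OCc2ccccc2)C1Cl | intermediate
17 | 4-alkenyl-2,3-bis(benzyloxy)cyclobut-2-en-1-one with the (S)-silyl ether side chain (C4 epimers) | O=C1C(OCc2ccccc2)=C(OCc2ccccc2)C1C(=C)[C@@H](O[Si](C)(C)C(C)(C)C)Cc1cccc(Oc2c(CO[Si](C)(C)C(C)(C)C)cccc2OCc2ccccc2)c1 | intermediate
18 | dienylketene, ketene and methylene unit cis across the central C=C | O=C=C(OCc2ccccc2)/C(OCc2ccccc2)=C\C(=C)[C@@H](O[Si](C)(C)C(C)(C)C)Cc1cccc(Oc2c(CO[Si](C)(C)C(C)(C)C)cccc2OCc2ccccc2)c1 | intermediate (not isolated)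
19 | 2,3-bis(benzyloxy)-5-substituted cyclohexa-2,4-dien-1-one | O=C1CC(=CC(OCc2ccccc2)=C1OCc1ccccc1)[C@@H](O[Si](C)(C)C(C)(C)C)Cc1cccc(Oc2c(CO[Si](C)(C)C(C)(C)C)cccc2OCc2ccccc2)c1 | intermediate (not isolated)
20 | ring A phenol, 2,3-bis(benzyloxy)-5-[(1S)-1-(TBS-oxy)-2-arylethyl]phenol | Oc1cc(cc(OCc2ccccc2)c1OCc1ccccc1)[C@@H](O[Si](C)(C)C(C)(C)C)Cc1cccc(Oc2c(CO[Si](C)(C)C(C)(C)C)cccc2OCc2ccccc2)c1 | intermediate
21 | 4-fluorobenzaldehyde | O=Cc1ccc(F)cc1 | starting material
22 | ring B aldehyde, bis(TBS) ether | O=Cc1ccc(cc1)Oc1cc(cc(OCc2ccccc2)c1OCc1ccccc1)[C@@H](O[Si](C)(C)C(C)(C)C)Cc1cccc(Oc2c(CO[Si](C)(C)C(C)(C)C)cccc2OCc2ccccc2)c1 | intermediate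
23 | ring B aldehyde with free ring C hydroxymethyl group | O=Cc1ccc(cc1)Oc1cc(cc(OCc2ccccc2)c1OCc1ccccc1)[C@@H](O[Si](C)(C)C(C)(C)C)Cc1cccc(Oc2c(CO)cccc2OCc2ccccc2)c1 | intermediate
24 | benzylic mesylate of 23 | O=Cc1ccc(cc1)Oc1cc(cc(OCc2ccccc2)c1OCc1ccccc1)[C@@H](O[Si](C)(C)C(C)(C)C)Cc1cccc(Oc2c(COS(C)(=O)=O)cccc2OCc2ccccc2)c1 | intermediate (not isolated)
25 | benzylic bromide | O=Cc1ccc(cc1)Oc1cc(cc(OCc2ccccc2)c1OCc1ccccc1)[C@@H](O[Si](C)(C)C(C)(C)C)Cc1cccc(Oc2c(CBr)cccc2OCc2ccccc2)c1 | intermediate
26 | benzyltriphenylphosphonium bromide | O=Cc1ccc(cc1)Oc1cc(cc(OCc2ccccc2)c1OCc1ccccc1)[C@@H](O[Si](C)(C)C(C)(C)C)Cc1cccc(Oc2c(C[P+](c3ccccc3)(c3ccccc3)c3ccccc3)cccc2OCc2ccccc2)c1.[Br-] | intermediate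
27 | phosphonium ylide | O=Cc1ccc(cc1)Oc1cc(cc(OCc2ccccc2)c1OCc1ccccc1)[C@@H](O[Si](C)(C)C(C)(C)C)Cc1cccc(Oc2c(C=P(c3ccccc3)(c3ccccc3)c3ccccc3)cccc2OCc2ccccc2)c1 | intermediate (not isolated)
28 | macrocyclic stilbene, tri-O-benzyl, O-TBS (E/Z mixture) | c1ccccc1COc1cc2cc(c1OCc1ccccc1)Oc1ccc(cc1)C=Cc1cccc(OCc3ccccc3)c1Oc1cccc(c1)C[C@@H]2O[Si](C)(C)C(C)(C)C | intermediate
29 | (S)-O-TBS ether of the target | Oc1cc2cc(c1O)Oc1ccc(cc1)CCc1cccc(O)c1Oc1cccc(c1)C[C@@H]2O[Si](C)(C)C(C)(C)C | intermediate
30 | CNP0333307.1, (S)-carbinol | Oc1cc2cc(c1O)Oc1ccc(cc1)CCc1cccc(O)c1Oc1cccc(c1)C[C@@H]2O | target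

## Step count and least certain steps

Total step count: 21. Longest linear sequence: 17 steps (3 to 30 through steps 2–9 and 13–21; the squarate branch, steps 10–12, joins at step 13).

Step 14 (key step).
- What may go wrong: the ring opening may turn the alkenyl group away from the ketene, and if that ketene is consumed by dimerisation or by traces of nucleophiles faster than it recloses, material is lost before the electrocyclisation. Premature ring opening during isolation of 17 would have the same effect.
- Fallback (ring A from a preformed arene; sets out from 6 and returns at 20): commercial 5-bromo-2,3-dihydroxybenzaldehyde is dibenzylated (BnBr, K2CO3) to 2,3-bis(benzyloxy)-5-bromobenzaldehyde F1. Baeyer–Villiger oxidation (mCPBA) gives 2,3-bis(benzyloxy)-5-bromophenyl formate F2, which is methanolysed (K2CO3, MeOH) to 2,3-bis(benzyloxy)-5-bromophenol F3 and silylated (TBSCl, imidazole) to the aryl silyl ether F4. Bromine–lithium exchange (n-BuLi, THF, −78 °C) gives the aryllithium F5, which is added to 6 (hydroxyl deprotonated beforehand) to give the aryl benzyl ketone F6. Asymmetric transfer hydrogenation with RuCl[(S,S)-TsDPEN](p-cymene) in HCO2H/Et3N should give the (S)-diol F7, and silylation gives the tris(TBS) ether F8. K2CO3 in MeOH cleaves only the aryl silyl ether and returns 20. The price is that the three oxygens are then differentiated by protecting-group steps.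

Step 13.
- What may go wrong: slow transfer of the branched α-alkenyl group from tin, leading to protodestannylation or homocoupling; decomposition of the labile chloride 16 before it couples; or bond formation at the benzyloxy-bearing terminus of the allyl-type palladium intermediate.
- Fallback (C–C bond by carbonyl addition instead of cross-coupling; sets out from 12 and 14 and returns at 22): tin–lithium exchange on 12 (n-BuLi, THF, −78 °C) gives the alkenyllithium F9, which adds to one carbonyl of 14 to give the 4-alkenyl-4-hydroxycyclobutenone F10. On heating (toluene, 110 °C, argon) the hydroxyl group turns outward and forces the alkenyl group inward, and the same electrocyclic sequence gives the hydroquinone F11. SNAr with 21 (K2CO3, DMF, degassed) at the less hindered hydroxyl gives the mono-aryl ether F12. The remaining hindered phenol is converted to the triflate F13 (Tf2O, pyridine) and removed by reduction (Pd(OAc)2, dppf, HCO2H, Et3N, DMF) to give 22.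

Step 9.
- What may go wrong: poor regioselectivity, with tin delivered to the terminal carbon because the bulky silyl ether shields the internal position, or radical addition giving the same wrong isomer.
- Fallback (Markovnikov hydrosilylation and halogen exchange; sets out from 11 and returns at 12): hydrosilylation with Et3SiH and [Cp*Ru(MeCN)3]PF6 (CH2Cl2, 0 °C) gives the α-triethylsilyl alkene F14. Iododesilylation (N-iodosuccinimide, 2,6-lutidine, hexafluoro-2-propanol, 0 °C) gives the 2-iodoalkene F15, and stannylation with (Bu3Sn)2 and Pd(PPh3)4 (toluene, 80 °C) returns 12.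

Step 19.
- What may go wrong: intermolecular olefination to dimers and oligomers instead of ring closure, or hydrolysis of the ylide during the slow addition.
- Fallback (reductive carbonyl coupling; sets out from 23 and returns at 28): oxidation of 23 with MnO2 (CH2Cl2) gives the dialdehyde F16, and McMurry coupling with low-valent titanium from TiCl4 and Zn (pyridine, THF, reflux, high dilution) closes the ring to 28.

## Further compounds

F1 | step 14 | 2,3-bis(benzyloxy)-5-bromobenzaldehyde | O=Cc1cc(Br)cc(OCc2ccccc2)c1OCc1ccccc1
F2 | step 14 | 2,3-bis(benzyloxy)-5-bromophenyl formate | O=COc1cc(Br)cc(OCc2ccccc2)c1OCc1ccccc1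
F3 | step 14 | 2,3-bis(benzyloxy)-5-bromophenol | Oc1cc(Br)cc(OCc2ccccc2)c1OCc1ccccc1
F4 | step 14 | [2,3-bis(benzyloxy)-5-bromophenoxy](tert-butyl)dimethylsilane | CC(C)(C)[Si](C)(C)Oc1cc(Br)cc(OCc2ccccc2)c1OCc1ccccc1
F5 | step 14 | 3,4-bis(benzyloxy)-5-(TBS-oxy)phenyllithium | [Li]c1cc(O[Si](C)(C)C(C)(C)C)c(OCc2ccccc2)c(OCc2ccccc2)c1
F6 | step 14 | aryl benzyl ketone, 1-[3,4-bis(benzyloxy)-5-(TBS-oxy)phenyl]-2-{3-[2-(benzyloxy)-6-(hydroxymethyl)phenoxy]phenyl}ethanone | CC(C)(C)[Si](C)(C)Oc1cc(cc(OCc2ccccc2)c1OCc1ccccc1)C(=O)Cc1cccc(Oc2c(CO)cccc2OCc2ccccc2)c1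
F7 | step 14 | (S)-diol from reduction of F6 | CC(C)(C)[Si](C)(C)Oc1cc(cc(OCc2ccccc2)c1OCc1ccccc1)[C@@H](O)Cc1cccc(Oc2c(CO)cccc2OCc2ccccc2)c1
F8 | step 14 | (S)-tris(TBS) ether | CC(C)(C)[Si](C)(C)Oc1cc(cc(OCc2ccccc2)c1OCc1ccccc1)[C@@H](O[Si](C)(C)C(C)(C)C)Cc1cccc(Oc2c(CO[Si](C)(C)C(C)(C)C)cccc2OCc2ccccc2)c1
F9 | step 13 | (S)-alkenyllithium from 12 | [Li]C(=C)[C@@H](O[Si](C)(C)C(C)(C)C)Cc1cccc(Oc2c(CO[Si](C)(C)C(C)(C)C)cccc2OCc2ccccc2)c1
F10 | step 13 | 4-alkenyl-2,3-bis(benzyloxy)-4-hydroxycyclobut-2-en-1-one (C4 epimers) | O=C1C(OCc2ccccc2)=C(OCc2ccccc2)C1(O)C(=C)[C@@H](O[Si](C)(C)C(C)(C)C)Cc1cccc(Oc2c(CO[Si](C)(C)C(C)(C)C)cccc2OCc2ccccc2)c1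
F11 | step 13 | 2,3-bis(benzyloxy)-5-substituted hydroquinone | Oc1cc(c(O)c(OCc2ccccc2)c1OCc1ccccc1)[C@@H](O[Si](C)(C)C(C)(C)C)Cc1cccc(Oc2c(CO[Si](C)(C)C(C)(C)C)cccc2OCc2ccccc2)c1
F12 | step 13 | hydroquinone mono(4-formylphenyl) ether | O=Cc1ccc(cc1)Oc1cc(c(O)c(OCc2ccccc2)c1OCc1ccccc1)[C@@H](O[Si](C)(C)C(C)(C)C)Cc1cccc(Oc2c(CO[Si](C)(C)C(C)(C)C)cccc2OCc2ccccc2)c1
F13 | step 13 | aryl triflate of F12 | O=Cc1ccc(cc1)Oc1cc(c(OS(=O)(=O)C(F)(F)F)c(OCc2ccccc2)c1OCc1ccccc1)[C@@H](O[Si](C)(C)C(C)(C)C)Cc1cccc(Oc2c(CO[Si](C)(C)C(C)(C)C)cccc2OCc2ccccc2)c1
F14 | step 9 | (S)-2-(triethylsilyl)but-1-ene derivative | C=C([Si](CC)(CC)CC)[C@@H](O[Si](C)(C)C(C)(C)C)Cc1cccc(Oc2c(CO[Si](C)(C)C(C)(C)C)cccc2OCc2ccccc2)c1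
F15 | step 9 | (S)-2-iodobut-1-ene derivative | C=C(I)[C@@H](O[Si](C)(C)C(C)(C)C)Cc1cccc(Oc2c(CO[Si](C)(C)C(C)(C)C)cccc2OCc2ccccc2)c1
F16 | step 19 | dialdehyde from oxidation of 23 | O=Cc1ccc(cc1)Oc1cc(cc(OCc2ccccc2)c1OCc1ccccc1)[C@@H](O[Si](C)(C)C(C)(C)C)Cc1cccc(Oc2c(C=O)cccc2OCc2ccccc2)c1
A1 | alternative 1 | (S)-macrocyclic carbinol, tris(TBS) ether | O[C@H]1Cc2cccc(c2)Oc2c(O[Si](C)(C)C(C)(C)C)cccc2CCc2ccc(cc2)Oc2cc1cc(O[Si](C)(C)C(C)(C)C)c2O[Si](C)(C)C(C)(C)C
A2 | alternative 1 | 19-membered macrocyclic α-(tributylstannyl) benzyl ether (configuration at the tin-bearing carbon left open) | CCCC[Sn](CCCC)(CCCC)C1OCc2cccc(c2)Oc2c(O[Si](C)(C)C(C)(C)C)cccc2CCc2ccc(cc2)Oc2cc1cc(O[Si](C)(C)C(C)(C)C)c2O[Si](C)(C)C(C)(C)C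
A3 | alternative 2 | open-chain tetra-aryl ketone with ring B newly formed | O=C(Cc1cccc(OCc3ccccc3)c1Oc1cccc(Br)c1)c1ccc(cc1)Oc1cc(cc(OCc3ccccc3)c1OCc3ccccc3)C1(C)OCCO1
A4 | alternative 2 | 5-acyl-2-pyrone carrying rings C and D | O=C1C=CC(=CO1)C(=O)Cc1cccc(OCc3ccccc3)c1Oc1cccc(Br)c1
A5 | alternative 2 | ring A aryl ethynyl ether | C#COc1cc(cc(OCc3ccccc3)c1OCc3ccccc3)C1(C)OCCO1
A6 | alternative 3 | macrocyclic deoxybenzoin, tribenzyl ether | O=C1Cc2cccc(c2)Oc2c(OCc3ccccc3)cccc2CCc2ccc(cc2)Oc2cc1cc(OCc3ccccc3)c2OCc3ccccc3
A7 | alternative 3 | open-chain ring A methyl ketone with ring D aryl bromide | CC(=O)c1cc(OCc3ccccc3)c(OCc3ccccc3)c(c1)Oc1ccc(cc1)CCc1cccc(OCc3ccccc3)c1Oc1cccc(Br)c1
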